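- The dusk flask starts slowly: after 90.0 min it has lost 6.70 % of its free monomer, a logarithmic slope of 0.0462 h⁻¹.

| flask | free monomer | initiator | impurity | remark | time |
|---|---|---|---|---|---|
| dusk | 0.10 M | 5 mol% | 0.73 mM | the very flask that is asked about, followed so far |  |
| spring | 0.10 M | 7.5 mol% | 0.73 mM | run made earlier |  |
| flask | 0.10 M | 5 mol% | 0.73 mM |  | 5.0 h |

- dusk (time / min: monomer in chains / %, free monomer / %): 8.00: 0.2, 99.9; 12.0: 0, 99.6; 20.0: 1.7, 98.6; 30.0: 1.4, 97.8; 50.0: 3.9, 96.7; 90.0: 7.6, 93.3
- spring (time / h: monomer in chains / %, free monomer / %): 0.667: 3.6, 95.3; 1.33: 9.2, 90.1; 2.00: 14.8, 84.8; 2.50: 20.1, 80.6; 3.00: 22.9, 76.7; 4.00: 30.8, 68.4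

(standard deviation of a reading: 0.5 percentage points)

- the average divides the monomer in chains by the number of chains begun, living and dead together
- the earlier runs were read with a standard deviation of 0.5 percentage points
- the earlier runs do not show the number of chains; that part of a forecast is a guess

* average number of monomer units in a chain (chains begun, living or dead) at 5.0 h
* part of the free monomer that has reacted at 5.0 h

- We suppose each impurity takes one initiator, so the dusk flask has 4.27 mM of net initiator, c(initiator) minus c(impurity) at the charge, and spring has 6.77 mM.
- Spring's last two readings give a slope of 0.115 h⁻¹; we take the late curve as pseudo-first-order and scale it by net initiator, which gives the dusk flask 0.0722 h⁻¹, steeper than the slope read at its start.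
- Run from the last dusk reading, this line reaches 27.5 % reacted at 5.0 h. Its half-life of 9.60 h is longer than that time, so we draw no level yet.
- For the chain count we set a ceiling at the net initiator, which with our reckoned c puts a floor under dp near 6.45.
- The forecast gave dp 5.7 (4.6 to 7.5) and c 26.5 % (24 % to 29.5 %), saying "Chains begun are a guess".
- The flask gives dp 10.2 and c 26.1 %.

    initiator → spent initiator A (k = 0.00750 min⁻¹)
    initiator + impurity → spent initiator B (k = 460 M⁻¹ min⁻¹)
    free monomer + initiator → living end + monomer in chains (k = 0.120 M⁻¹ min⁻¹)
    free monomer + living end → monomer in chains + living end, rate k4*[living end]*[free monomer] (k = 0.460 M⁻¹ min⁻¹)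
    monomer in chains + living end → free monomer + living end, rate k5*[living end] as long as [monomer in chains] is above zero (k = 0.00260 min⁻¹)

- At 5.00 h the flask holds 0.00257 M of living end, 0.00168 M of spent initiator A and 0.0195 mM of initiator, together 4.27 mM, the net initiator again. At 2.74 h initiator in the flask enters chains 1.4 times as fast as it becomes spent initiator A, and at the asked time the living ends stand below the ceiling, with dp above the floor.
- The neighbour charged with 0.25 M has 11.8 mM of net initiator, so its scaled slope 0.199 h⁻¹, run from the charge, gives 63.0 % reacted and a dp floor near 13.3; computed, that neighbour reaches c 68.3 % and dp 18.5.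

Readings and results are simulated with constants of no real substance, noise included.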